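Plan
1. The target is epicatechin-(4β→8)-epifisetinidol-(4β→8)-catechin. After removal of thirteen benzyl ethers, the retrosynthesis cuts O1–C2 of the middle ring C, then C5–C6, C6–C7, C8–C8a and C4a–C8a of the middle ring A.
2. Enabling feature: the middle ring A carries oxygen only on C7 and C8a and hydrogen on C5 and C6. Upper C4 sits on C8 between both oxygens, and the unit's own C4 sits on C4a. An alkenylketene and a siloxyalkyne assemble exactly this 1-hydroxy-2-alkyl-3-siloxy-6-alkylbenzene, whereas electrophilic substitution of a 5-deoxyflavan would go to C6.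
3. Fragment 1 brings C7 and C8 as a siloxyalkyne on C4β of benzylated epicatechin. Fragment 2 brings C4a, C5, C8a and C6 as an E-diazo enone at the end of the chain C4–C3–C2, which hangs on C8 of benzylated catechin.
4. Forward order: the chain is joined to lower C8 (formylation, Wittig, Ireland–Claisen, aryl Grignard) and lengthened (cross-metathesis, diazo transfer). The middle ring A closes in the benzannulation, the middle ring C closes last (Mitsunobu), and hydrogenolysis ends the route.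
5. Stereochemistry: C2 and C3 of the upper and lower units come from (−)-epicatechin and (+)-catechin, and upper C4 from β-face attack on the C4 cation. Middle C3 and C4 come from chirality transfer in the Ireland–Claisen step out of a CBS-made (R)-carbinol. Middle C2 comes from a chelation-controlled reduction (2S), which the Mitsunobu closure inverts to 2R.

Key step: step 21

Remark: every flavan unit keeps the usual locants (O1, C2, C3, C4, C4a, C5 to C8, C8a; ring A benzo, ring B catechol, ring C pyran). "Cat8" stands for 3,5,7,3',4'-penta-O-benzylcatechin-8-yl (2R,3S) and "Epi4β" for 3,5,7,3',4'-penta-O-benzylepicatechin-4β-yl (2R,3R, 3,4-trans). Compounds 5, 17, 20, 26 and 31 are taken as purchased.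

Step 1
Reactants: 1 (−)-epicatechin
Product: 2 5,7,3',4'-tetra-O-benzyl-(−)-epicatechin
Conditions: BnBr, K2CO3, DMF, 0 °C → rt
Reagents that add atoms: benzyl bromide BrCc1ccccc1
Why: Williamson etherification in which the carbonate deprotonates only the four phenols, so the C3 alcohol stays free and C2 and C3 are not touched.

Step 2
Reactants: 2 5,7,3',4'-tetra-O-benzyl-(−)-epicatechin
Product: 3 3,5,7,3',4'-penta-O-benzyl-(−)-epicatechin
Conditions: NaH, BnBr, Bu4NI (cat.), DMF, 0 °C → rt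
Reagents that add atoms: benzyl bromide BrCc1ccccc1
Why: Williamson etherification of the secondary alkoxide, safe for C2 because no free ring B phenol is left that could open ring C under base.

Step 3
Reactants: 3 3,5,7,3',4'-penta-O-benzyl-(−)-epicatechin
Product: 4 4β-(2-ethoxyethoxy)-3,5,7,3',4'-penta-O-benzylepicatechin (2,3-cis-3,4-trans)
Conditions: DDQ, EtOCH2CH2OH, CH2Cl2, rt
Reagents that add atoms: 2-ethoxyethanol CCOCCO
Why: DDQ benzylic oxidation removes hydride from C4, the position activated by the three ring A oxygens, and the alcohol traps the cation from the β face opposite to the C2 aryl and C3 benzyloxy groups.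

Step 4
Reactants: 4 4β-(2-ethoxyethoxy)-penta-O-benzylepicatechin; 5 potassium trifluoro[(trimethylsilyl)ethynyl]borate
Product: 6 4β-[(trimethylsilyl)ethynyl]-3,5,7,3',4'-penta-O-benzylepicatechin
Conditions: BF3·OEt2, CH2Cl2–MeCN, −40 → 0 °C
Reagents that add atoms: none
Why: Lewis acid-promoted SN1 alkynylation of an activated benzylic ether with an alkynyltrifluoroborate, in which the alkynyldifluoroborane made from 5 binds and ionizes the chelating ether and passes its alkynyl group to the C4 cation from the β face, trans to the 3-benzyloxy group as carbon nucleophiles do throughout the epicatechin series.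

Step 5
Reactants: 6 4β-[(trimethylsilyl)ethynyl]-penta-O-benzylepicatechin
Product: 7 4β-ethynyl-3,5,7,3',4'-penta-O-benzylepicatechin
Conditions: K2CO3 (cat.), MeOH–THF, rt
Reagents that add atoms: none
Why: Methoxide-catalysed protiodesilylation of an alkynylsilane, too mild to deprotonate the propargylic C4–H.

Step 6
Reactants: 7 4β-ethynyl-penta-O-benzylepicatechin
Product: 10 4β-[(triisopropylsiloxy)ethynyl]-3,5,7,3',4'-penta-O-benzylepicatechin, via lithium acetylide 8 (not isolated), via lithium ynolate 9 (not isolated)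
Conditions: n-BuLi, THF, −78 °C; t-BuOOLi (from t-BuOOH and LiN(SiMe3)2), −78 → 0 °C; i-Pr3SiOTf, −78 → 0 °C
Reagents that add atoms: n-butyllithium [Li]CCCC (lithium stays only in 8 and 9); tert-butyl hydroperoxide CC(C)(C)OO; triisopropylsilyl triflate CC(C)[Si](OS(=O)(=O)C(F)(F)F)(C(C)C)C(C)C
Why: Oxidation of a lithium acetylide by lithium tert-butyl peroxide to the ynolate followed by O-silylation, where the bulky silyl triflate goes to oxygen and gives an isolable siloxyalkyne without touching C4.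

Step 7
Reactants: 11 (+)-catechin
Product: 12 5,7,3',4'-tetra-O-benzyl-(+)-catechin
Conditions: BnBr, K2CO3, DMF, 0 °C → rt
Reagents that add atoms: benzyl bromide BrCc1ccccc1
Why: Williamson etherification selective for the four phenols, as in step 1.

Step 8
Reactants: 12 5,7,3',4'-tetra-O-benzyl-(+)-catechin
Product: 13 3,5,7,3',4'-penta-O-benzyl-(+)-catechin
Conditions: NaH, BnBr, Bu4NI (cat.), DMF, 0 °C → rt
Reagents that add atoms: benzyl bromide BrCc1ccccc1
Why: Williamson etherification of the remaining secondary alcohol, as in step 2.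

Step 9
Reactants: 13 3,5,7,3',4'-penta-O-benzyl-(+)-catechin
Product: 14 8-bromo-3,5,7,3',4'-penta-O-benzylcatechin
Conditions: NBS, CH2Cl2, −78 °C → rt
Reagents that add atoms: N-bromosuccinimide O=C1CCC(=O)N1Br
Why: Electrophilic aromatic bromination, which in benzylated catechins goes to C8 as the most nucleophilic ring A carbon and stops at the monobromide with one equivalent of reagent.

Step 10
Reactants: 14 8-bromo-penta-O-benzylcatechin
Product: 16 8-formyl-3,5,7,3',4'-penta-O-benzylcatechin, via aryllithium 15 (not isolated)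
Conditions: n-BuLi, THF, −78 °C; DMF, −78 °C → rt; H2O
Reagents that add atoms: n-butyllithium [Li]CCCC (lithium stays only in 15); N,N-dimethylformamide CN(C)C=O
Why: Bromine–lithium exchange, faster at −78 °C than deprotonation of the benzyl ethers, followed by Bouveault formylation, which fixes the future middle C4 on lower C8.

Step 11
Reactants: 16 8-formyl-penta-O-benzylcatechin; 17 1-(triphenylphosphoranylidene)propan-2-one
Product: 18 (E)-4-(Cat8)but-3-en-2-one
Conditions: toluene, 110 °C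
Reagents that add atoms: none
Why: Wittig olefination with a stabilized ylide, which gives the E-enone and tolerates the hindered, electron-rich aldehyde on heating.

Step 12
Reactants: 18 (E)-4-(Cat8)but-3-en-2-one
Product: 19 (2R,3E)-4-(Cat8)but-3-en-2-ol
Conditions: (S)-2-methyl-CBS-oxazaborolidine (20 mol %), BH3·SMe2, THF, −30 °C; MeOH; Et3N-washed silica
Reagents that add atoms: none
Why: Corey–Bakshi–Shibata reduction in which the (S)-catalyst places the large alkenyl arm away from its boron substituent and delivers hydride to the face that gives the (R)-carbinol, a reagent control that overrides the remote catechin stereocentres.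

Step 13
Reactants: 19 (2R,3E)-4-(Cat8)but-3-en-2-ol; 20 benzyloxyacetic acid
Product: 21 (2R,3E)-4-(Cat8)but-3-en-2-yl benzyloxyacetate
Conditions: DCC, DMAP (cat.), CH2Cl2, 0 °C → rt
Reagents that add atoms: none
Why: Steglich esterification acylates the oxygen without breaking the C–O bond, so the carbinol configuration is kept, and its acid-free medium avoids ionization of the electron-rich allylic system.

Step 14
Reactants: 21 (2R,3E)-4-(Cat8)but-3-en-2-yl benzyloxyacetate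
Product: 24 (2R,3R,4E)-2-benzyloxy-3-(Cat8)hex-4-enoic acid, via silyl ketene acetal 22 (not isolated), via silyl ester 23 (not isolated)
Conditions: LiN(SiMe3)2, Me3SiCl, THF, −78 °C → rt; aq. K2CO3, then citric acid
Reagents that add atoms: chlorotrimethylsilane C[Si](C)(C)Cl (the silyl group stays only in 22 and 23)
Why: Ireland–Claisen rearrangement in which lithium chelation by the benzyloxy oxygen fixes the Z ketene acetal, and a chair transition state with the carbinol methyl group equatorial transfers the (R) C–O chirality suprafacially to the new benzylic carbon (middle C4, R) and sets the α-carbon (middle C3, R) syn to it, leaving an E-propenyl group.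

Step 15
Reactants: 24 (2R,3R,4E)-2-benzyloxy-3-(Cat8)hex-4-enoic acid
Product: 25 (2R,3R,4E)-2-benzyloxy-3-(Cat8)-N-methoxy-N-methylhex-4-enamide
Conditions: MeNH(OMe)·HCl, EDC·HCl, HOBt (cat.), N-methylmorpholine, CH2Cl2, 0 °C → rt
Reagents that add atoms: N,O-dimethylhydroxylamine hydrochloride CNOC.Cl
Why: Carbodiimide amide coupling to the Weinreb amide through the HOBt ester, a mild activation that does not epimerize the α-alkoxy carbon.

Step 16
Reactants: 25 Weinreb amide; 26 4-bromo-1,2-bis(benzyloxy)benzene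
Product: 28 (2R,3R,4E)-2-benzyloxy-1-[3,4-bis(benzyloxy)phenyl]-3-(Cat8)hex-4-en-1-one, via Grignard reagent 27 (not isolated)
Conditions: 26, Mg, THF, 50 °C; then 25, THF, 0 °C → rt; aq. NH4Cl
Reagents that add atoms: magnesium [Mg] (stays only in 27)
Why: Weinreb ketone synthesis, in which the magnesium chelate of the tetrahedral adduct prevents a second addition and shields the α-stereocentre from enolization until work-up.

Step 17
Reactants: 28 aryl ketone
Product: 29 (1S,2R,3R,4E)-2-benzyloxy-1-[3,4-bis(benzyloxy)phenyl]-3-(Cat8)hex-4-en-1-ol (1,2-anti; carbinol carbon is middle C2)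
Conditions: Zn(BH4)2, Et2O–CH2Cl2, −30 → 0 °C
Reagents that add atoms: none
Why: Cram-chelate reduction in which zinc ties the carbonyl and α-benzyloxy oxygens into a five-membered ring and hydride enters from the face of the small C–H substituent, which gives the 1,2-anti alcohol with middle C2 as S.

Step 18
Reactants: 29 anti alcohol
Product: 30 tert-butyldimethylsilyl ether of 29 (1S,2R,3R,4E)
Conditions: t-BuMe2SiOTf, 2,6-lutidine, CH2Cl2, −78 → 0 °C
Reagents that add atoms: tert-butyldimethylsilyl triflate CC(C)(C)[Si](C)(C)OS(=O)(=O)C(F)(F)F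
Why: Silylation with the reactive silyl triflate and a hindered base covers the crowded benzylic alcohol on oxygen without ionizing it, so C2 keeps its configuration.

Step 19
Reactants: 30 silyl ether; 31 methyl vinyl ketone
Product: 32 (3E,5R,6R,7S)-6-benzyloxy-7-[3,4-bis(benzyloxy)phenyl]-7-(tert-butyldimethylsiloxy)-5-(Cat8)hept-3-en-2-one
Conditions: 31 (excess), second-generation Hoveyda–Grubbs catalyst (10 mol %), toluene, 60 °C
Reagents that add atoms: none
Why: Olefin cross-metathesis between an alkene too hindered to dimerize and an electron-poor enone that homodimerizes slowly, which favours the E cross product under neutral conditions that cannot epimerize C4.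

Step 20
Reactants: 32 methyl enone
Product: 34 (3E,5R,6R,7S)-6-benzyloxy-7-[3,4-bis(benzyloxy)phenyl]-7-(tert-butyldimethylsiloxy)-5-(Cat8)-1-diazohept-3-en-2-one, via trifluoroacetyl ketone 33 (not isolated)
Conditions: LiN(SiMe3)2, THF, −78 °C; CF3CO2CH2CF3; 5 % HCl wash; then 4-AcNHC6H4SO2N3, Et3N, H2O, MeCN–CH2Cl2, rt
Reagents that add atoms: 2,2,2-trifluoroethyl trifluoroacetate O=C(OCC(F)(F)F)C(F)(F)F (the acyl group stays only in 33); 4-acetamidobenzenesulfonyl azide CC(=O)Nc1ccc(cc1)S(=O)(=O)N=[N+]=[N-]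
Why: Detrifluoroacetylative diazo transfer, in which kinetic enolization at the methyl group (not at the γ C4–H) and trifluoroacetylation activate that carbon for the Regitz-type transfer, a route to diazo enones that avoids diazomethane and its cycloaddition to the enone.

Step 21
Reactants: 34 E-diazo enone; 10 siloxyalkyne
Product: 39 seco-trimer phenol (middle ring A complete: OH on C8a; Epi4β on C8; OSi(i-Pr)3 on C7; H on C6 and C5; chain C4H(Cat8)–C3H(OBn)–C2H(OSiMe2t-Bu)Ar on C4a; 2S,3R,4R), via alkenylketene 35 (not isolated), via cyclobutenone 36 (not isolated), via dienylketene 37 (not isolated), via cyclohexadienone 38 (not isolated)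
Conditions: 10 (slight excess), hν (medium-pressure Hg lamp, Pyrex filter, λ > 300 nm), degassed ClCH2CH2Cl, 20 °C; then 80 °C in the dark
Reagents that add atoms: none
Why: Light above 300 nm is absorbed only by the diazo enone, which loses N2 with a concerted 1,2-shift of the alkenyl group (photochemical Wolff rearrangement, C5–C6) to give alkenylketene 35, and the carbon-substituted, nucleophilic terminus of siloxyalkyne 10 adds to the ketene carbonyl carbon in a [2+2] cycloaddition (C8–C8a and C6–C7) to give cyclobutenone 36. Heat or light then opens 36 by 4π electrocyclic cleavage of C6–C8a to dienylketene 37, whose 6π electrocyclization (C4a–C8a) gives dienone 38, and enolization delivers phenol 39. The closest known reaction type is the Danheiser benzannulation of α-diazo ketones with triisopropylsiloxyalkynes to resorcinol monosilyl ethers, for which acyclic E-diazo enones and siloxyalkynes with a branched alkyl group are known partners, so only the size of the partners is new. The four-membered ring closes by cycloaddition and is transient, and the only lasting ring, the middle ring A, closes by thermal disrotatory 6π electrocyclization followed by aromatization. No lasting stereocentre is created (the sp3 carbons of 36 and 38 become aromatic), and the neutral medium leaves upper C4, middle C2 to C4 and both interflavan benzylic positions untouched. The step needs regioselectivity in the [2+2] event, secured by the polarization of the ynol silyl ether that places the upper unit on C8 between the free C8a phenol and the C7 silyl ether, and chemoselectivity of the ketene, secured by the absence of OH groups in both partners and by the E alkene, which keeps C4–H out of reach of a 1,5-hydrogen shift.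

Step 22
Reactants: 39 seco-trimer phenol
Product: 40 seco-trimer triol (free C2–OH, C7–OH and C8a–OH; 2S,3R,4R)
Conditions: Bu4NF, AcOH, THF, 0 °C → rt
Reagents that add atoms: none
Why: Fluoride-driven cleavage of the aryl and the alkyl silyl ether, buffered with acetic acid so that the resorcinol is handled as the neutral phenol and no stereocentre is exposed to strong base.

Step 23
Reactants: 40 seco-trimer triol
Product: 41 trideca-O-benzyl trimer with free 7-OH on the middle unit (middle unit 2R,3R,4R, 2,3-cis-3,4-trans)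
Conditions: PPh3, DIAD, toluene (high dilution), 0 °C → rt
Reagents that add atoms: none
Why: Intramolecular Mitsunobu etherification (6-exo-tet) in which the C8a phenol displaces the oxyphosphonium group at C2 with inversion (2S to 2R), while the C7 phenol cannot reach C2 and the apolar solvent, low temperature and the inductive pull of the C3 benzyloxy group work against ionization.

Step 24
Reactants: 41 trideca-O-benzyl trimer
Product: 42 epicatechin-(4β→8)-epifisetinidol-(4β→8)-catechin (target)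
Conditions: H2 (1 atm), Pd(OH)2/C, THF–MeOH–H2O, rt
Reagents that add atoms: none
Why: Catalytic hydrogenolysis of the thirteen benzyl ethers under neutral conditions, which in benzylated proanthocyanidins spare the interflavan C–C bonds and the cyclic C2–O1 bonds.

Compound list
1 | (−)-epicatechin (2R,3R) | Oc1cc(O)c2c(c1)O[C@H](c1ccc(O)c(O)c1)[C@H](O)C2 | starting material
2 | 5,7,3',4'-tetra-O-benzyl-(−)-epicatechin | c9ccccc9COc1cc(OCc9ccccc9)c2c(c1)O[C@H](c3ccc(OCc9ccccc9)c(OCc9ccccc9)c3)[C@H](O)C2 | intermediate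
3 | 3,5,7,3',4'-penta-O-benzyl-(−)-epicatechin | c9ccccc9COc1cc(OCc9ccccc9)c2c(c1)O[C@H](c3ccc(OCc9ccccc9)c(OCc9ccccc9)c3)[C@H](OCc9ccccc9)C2 | intermediate
4 | 4β-(2-ethoxyethoxy)-penta-O-benzylepicatechin | c9ccccc9COc1cc(OCc9ccccc9)c2c(c1)O[C@H](c3ccc(OCc9ccccc9)c(OCc9ccccc9)c3)[C@H](OCc9ccccc9)[C@H]2OCCOCC | intermediate
5 | potassium trifluoro[(trimethylsilyl)ethynyl]borate | C[Si](C)(C)C#C[B-](F)(F)F.[K+] | starting material
6 | 4β-[(trimethylsilyl)ethynyl]-penta-O-benzylepicatechin | c9ccccc9COc1cc(OCc9ccccc9)c2c(c1)O[C@H](c3ccc(OCc9ccccc9)c(OCc9ccccc9)c3)[C@H](OCc9ccccc9)[C@H]2C#C[Si](C)(C)C | intermediate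
7 | 4β-ethynyl-penta-O-benzylepicatechin | c9ccccc9COc1cc(OCc9ccccc9)c2c(c1)O[C@H](c3ccc(OCc9ccccc9)c(OCc9ccccc9)c3)[C@H](OCc9ccccc9)[C@H]2C#C | intermediate
8 | lithium acetylide of 7 | c9ccccc9COc1cc(OCc9ccccc9)c2c(c1)O[C@H](c3ccc(OCc9ccccc9)c(OCc9ccccc9)c3)[C@H](OCc9ccccc9)[C@H]2C#C[Li] | intermediate
9 | lithium ynolate (Epi4β–C≡C–OLi) | c9ccccc9COc1cc(OCc9ccccc9)c2c(c1)O[C@H](c3ccc(OCc9ccccc9)c(OCc9ccccc9)c3)[C@H](OCc9ccccc9)[C@H]2C#CO[Li] | intermediate
10 | 4β-[(triisopropylsiloxy)ethynyl]-penta-O-benzylepicatechin | c9ccccc9COc1cc(OCc9ccccc9)c2c(c1)O[C@H](c3ccc(OCc9ccccc9)c(OCc9ccccc9)c3)[C@H](OCc9ccccc9)[C@H]2C#CO[Si](C(C)C)(C(C)C)C(C)C | intermediate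
11 | (+)-catechin (2R,3S) | Oc1cc(O)c2c(c1)O[C@H](c1ccc(O)c(O)c1)[C@@H](O)C2 | starting material
12 | 5,7,3',4'-tetra-O-benzyl-(+)-catechin | c9ccccc9COc1cc(OCc9ccccc9)c2c(c1)O[C@H](c3ccc(OCc9ccccc9)c(OCc9ccccc9)c3)[C@@H](O)C2 | intermediate
13 | 3,5,7,3',4'-penta-O-benzyl-(+)-catechin | c9ccccc9COc1cc(OCc9ccccc9)c2c(c1)O[C@H](c3ccc(OCc9ccccc9)c(OCc9ccccc9)c3)[C@@H](OCc9ccccc9)C2 | intermediate
14 | 8-bromo-penta-O-benzylcatechin | Brc1c(OCc9ccccc9)cc(OCc9ccccc9)c2c1O[C@H](c3ccc(OCc9ccccc9)c(OCc9ccccc9)c3)[C@@H](OCc9ccccc9)C2 | intermediate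
15 | 8-lithio-penta-O-benzylcatechin | [Li]c1c(OCc9ccccc9)cc(OCc9ccccc9)c2c1O[C@H](c3ccc(OCc9ccccc9)c(OCc9ccccc9)c3)[C@@H](OCc9ccccc9)C2 | intermediate
16 | 8-formyl-penta-O-benzylcatechin | O=Cc1c(OCc9ccccc9)cc(OCc9ccccc9)c2c1O[C@H](c3ccc(OCc9ccccc9)c(OCc9ccccc9)c3)[C@@H](OCc9ccccc9)C2 | intermediate
17 | 1-(triphenylphosphoranylidene)propan-2-one | CC(=O)C=P(c1ccccc1)(c1ccccc1)c1ccccc1 | starting material
18 | (E)-4-(Cat8)but-3-en-2-one | CC(=O)/C=C/c1c(OCc9ccccc9)cc(OCc9ccccc9)c2c1O[C@H](c3ccc(OCc9ccccc9)c(OCc9ccccc9)c3)[C@@H](OCc9ccccc9)C2 | intermediate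
19 | (2R,3E)-4-(Cat8)but-3-en-2-ol | C[C@@H](O)/C=C/c1c(OCc9ccccc9)cc(OCc9ccccc9)c2c1O[C@H](c3ccc(OCc9ccccc9)c(OCc9ccccc9)c3)[C@@H](OCc9ccccc9)C2 | intermediate
20 | benzyloxyacetic acid | OC(=O)COCc1ccccc1 | starting material
21 | (2R,3E)-4-(Cat8)but-3-en-2-yl benzyloxyacetate | C[C@@H](OC(=O)COCc9ccccc9)/C=C/c1c(OCc9ccccc9)cc(OCc9ccccc9)c2c1O[C@H](c3ccc(OCc9ccccc9)c(OCc9ccccc9)c3)[C@@H](OCc9ccccc9)C2 | intermediate
22 | (Z)-trimethylsilyl ketene acetal of 21 | C[C@@H](O/C(O[Si](C)(C)C)=C/OCc9ccccc9)/C=C/c1c(OCc9ccccc9)cc(OCc9ccccc9)c2c1O[C@H](c3ccc(OCc9ccccc9)c(OCc9ccccc9)c3)[C@@H](OCc9ccccc9)C2 | intermediate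
23 | trimethylsilyl ester of 24 | C[Si](C)(C)OC(=O)[C@H](OCc9ccccc9)[C@H](/C=C/C)c1c(OCc9ccccc9)cc(OCc9ccccc9)c2c1O[C@H](c3ccc(OCc9ccccc9)c(OCc9ccccc9)c3)[C@@H](OCc9ccccc9)C2 | intermediate
24 | (2R,3R,4E)-2-benzyloxy-3-(Cat8)hex-4-enoic acid | OC(=O)[C@H](OCc9ccccc9)[C@H](/C=C/C)c1c(OCc9ccccc9)cc(OCc9ccccc9)c2c1O[C@H](c3ccc(OCc9ccccc9)c(OCc9ccccc9)c3)[C@@H](OCc9ccccc9)C2 | intermediate
25 | Weinreb amide of 24 (2R,3R,4E) | CON(C)C(=O)[C@H](OCc9ccccc9)[C@H](/C=C/C)c1c(OCc9ccccc9)cc(OCc9ccccc9)c2c1O[C@H](c3ccc(OCc9ccccc9)c(OCc9ccccc9)c3)[C@@H](OCc9ccccc9)C2 | intermediate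
26 | 4-bromo-1,2-bis(benzyloxy)benzene | Brc1ccc(OCc2ccccc2)c(OCc2ccccc2)c1 | starting material
27 | 3,4-bis(benzyloxy)phenylmagnesium bromide | Br[Mg]c1ccc(OCc2ccccc2)c(OCc2ccccc2)c1 | intermediate
28 | (2R,3R,4E)-2-benzyloxy-1-[3,4-bis(benzyloxy)phenyl]-3-(Cat8)hex-4-en-1-one | O=C(c3ccc(OCc9ccccc9)c(OCc9ccccc9)c3)[C@H](OCc9ccccc9)[C@H](/C=C/C)c1c(OCc9ccccc9)cc(OCc9ccccc9)c2c1O[C@H](c3ccc(OCc9ccccc9)c(OCc9ccccc9)c3)[C@@H](OCc9ccccc9)C2 | intermediate
29 | (1S,2R,3R,4E)-2-benzyloxy-1-[3,4-bis(benzyloxy)phenyl]-3-(Cat8)hex-4-en-1-ol | O[C@@H](c3ccc(OCc9ccccc9)c(OCc9ccccc9)c3)[C@H](OCc9ccccc9)[C@H](/C=C/C)c1c(OCc9ccccc9)cc(OCc9ccccc9)c2c1O[C@H](c3ccc(OCc9ccccc9)c(OCc9ccccc9)c3)[C@@H](OCc9ccccc9)C2 | intermediate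
30 | tert-butyldimethylsilyl ether of 29 | CC(C)(C)[Si](C)(C)O[C@@H](c3ccc(OCc9ccccc9)c(OCc9ccccc9)c3)[C@H](OCc9ccccc9)[C@H](/C=C/C)c1c(OCc9ccccc9)cc(OCc9ccccc9)c2c1O[C@H](c3ccc(OCc9ccccc9)c(OCc9ccccc9)c3)[C@@H](OCc9ccccc9)C2 | intermediate
31 | methyl vinyl ketone | CC(=O)C=C | starting material
32 | (3E,5R,6R,7S)-methyl enone | CC(C)(C)[Si](C)(C)O[C@@H](c3ccc(OCc9ccccc9)c(OCc9ccccc9)c3)[C@H](OCc9ccccc9)[C@H](/C=C/C(C)=O)c1c(OCc9ccccc9)cc(OCc9ccccc9)c2c1O[C@H](c3ccc(OCc9ccccc9)c(OCc9ccccc9)c3)[C@@H](OCc9ccccc9)C2 | intermediate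
33 | α-trifluoroacetyl derivative of 32 | CC(C)(C)[Si](C)(C)O[C@@H](c3ccc(OCc9ccccc9)c(OCc9ccccc9)c3)[C@H](OCc9ccccc9)[C@H](/C=C/C(=O)CC(=O)C(F)(F)F)c1c(OCc9ccccc9)cc(OCc9ccccc9)c2c1O[C@H](c3ccc(OCc9ccccc9)c(OCc9ccccc9)c3)[C@@H](OCc9ccccc9)C2 | intermediate
34 | (3E,5R,6R,7S)-diazo enone | CC(C)(C)[Si](C)(C)O[C@@H](c3ccc(OCc9ccccc9)c(OCc9ccccc9)c3)[C@H](OCc9ccccc9)[C@H](/C=C/C(=O)C=[N+]=[N-])c1c(OCc9ccccc9)cc(OCc9ccccc9)c2c1O[C@H](c3ccc(OCc9ccccc9)c(OCc9ccccc9)c3)[C@@H](OCc9ccccc9)C2 | intermediate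
35 | alkenylketene (hepta-1,3-dien-1-one, 3E,5R,6R,7S) | CC(C)(C)[Si](C)(C)O[C@@H](c3ccc(OCc9ccccc9)c(OCc9ccccc9)c3)[C@H](OCc9ccccc9)[C@H](/C=C/C=C=O)c1c(OCc9ccccc9)cc(OCc9ccccc9)c2c1O[C@H](c3ccc(OCc9ccccc9)c(OCc9ccccc9)c3)[C@@H](OCc9ccccc9)C2 | intermediate
36 | 4-alkenyl-2-(Epi4β)-3-(triisopropylsiloxy)cyclobut-2-enone (ring sp3 carbon undefined) | CC(C)(C)[Si](C)(C)O[C@@H](c3ccc(OCc9ccccc9)c(OCc9ccccc9)c3)[C@H](OCc9ccccc9)[C@H](/C=C/C6C(=O)C([C@@H]4[C@@H](OCc9ccccc9)[C@@H](c3ccc(OCc9ccccc9)c(OCc9ccccc9)c3)Oc5cc(OCc9ccccc9)cc(OCc9ccccc9)c45)=C6O[Si](C(C)C)(C(C)C)C(C)C)c1c(OCc9ccccc9)cc(OCc9ccccc9)c2c1O[C@H](c3ccc(OCc9ccccc9)c(OCc9ccccc9)c3)[C@@H](OCc9ccccc9)C2 | intermediate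
37 | dienylketene (reactive geometry) | CC(C)(C)[Si](C)(C)O[C@@H](c3ccc(OCc9ccccc9)c(OCc9ccccc9)c3)[C@H](OCc9ccccc9)[C@H](/C=C/C=C(\C([C@@H]4[C@@H](OCc9ccccc9)[C@@H](c3ccc(OCc9ccccc9)c(OCc9ccccc9)c3)Oc5cc(OCc9ccccc9)cc(OCc9ccccc9)c45)=C=O)O[Si](C(C)C)(C(C)C)C(C)C)c1c(OCc9ccccc9)cc(OCc9ccccc9)c2c1O[C@H](c3ccc(OCc9ccccc9)c(OCc9ccccc9)c3)[C@@H](OCc9ccccc9)C2 | intermediate
38 | cyclohexa-2,4-dienone (ring sp3 carbon undefined) | CC(C)(C)[Si](C)(C)O[C@@H](c3ccc(OCc9ccccc9)c(OCc9ccccc9)c3)[C@H](OCc9ccccc9)[C@H](C6C=CC(O[Si](C(C)C)(C(C)C)C(C)C)=C([C@@H]4[C@@H](OCc9ccccc9)[C@@H](c3ccc(OCc9ccccc9)c(OCc9ccccc9)c3)Oc5cc(OCc9ccccc9)cc(OCc9ccccc9)c45)C6=O)c1c(OCc9ccccc9)cc(OCc9ccccc9)c2c1O[C@H](c3ccc(OCc9ccccc9)c(OCc9ccccc9)c3)[C@@H](OCc9ccccc9)C2 | intermediate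
39 | seco-trimer phenol (C8a–OH, C7–OSi(i-Pr)3, C2–OSiMe2t-Bu; 2S,3R,4R) | CC(C)(C)[Si](C)(C)O[C@@H](c3ccc(OCc9ccccc9)c(OCc9ccccc9)c3)[C@H](OCc9ccccc9)[C@H](c1ccc(O[Si](C(C)C)(C(C)C)C(C)C)c([C@@H]4[C@@H](OCc9ccccc9)[C@@H](c3ccc(OCc9ccccc9)c(OCc9ccccc9)c3)Oc5cc(OCc9ccccc9)cc(OCc9ccccc9)c45)c1O)c1c(OCc9ccccc9)cc(OCc9ccccc9)c2c1O[C@H](c3ccc(OCc9ccccc9)c(OCc9ccccc9)c3)[C@@H](OCc9ccccc9)C2 | intermediate
40 | seco-trimer triol (2S,3R,4R) | O[C@@H](c3ccc(OCc9ccccc9)c(OCc9ccccc9)c3)[C@H](OCc9ccccc9)[C@H](c1ccc(O)c([C@@H]4[C@@H](OCc9ccccc9)[C@@H](c3ccc(OCc9ccccc9)c(OCc9ccccc9)c3)Oc5cc(OCc9ccccc9)cc(OCc9ccccc9)c45)c1O)c1c(OCc9ccccc9)cc(OCc9ccccc9)c2c1O[C@H](c3ccc(OCc9ccccc9)c(OCc9ccccc9)c3)[C@@H](OCc9ccccc9)C2 | intermediate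
41 | trideca-O-benzyl trimer, middle 7-OH free | c9ccccc9COc1cc(OCc9ccccc9)c2c(c1)O[C@H](c3ccc(OCc9ccccc9)c(OCc9ccccc9)c3)[C@H](OCc9ccccc9)[C@H]2c1c(O)ccc2c1O[C@H](c3ccc(OCc9ccccc9)c(OCc9ccccc9)c3)[C@H](OCc9ccccc9)[C@H]2c1c(OCc9ccccc9)cc(OCc9ccccc9)c2c1O[C@H](c3ccc(OCc9ccccc9)c(OCc9ccccc9)c3)[C@@H](OCc9ccccc9)C2 | intermediate
42 | epicatechin-(4β→8)-epifisetinidol-(4β→8)-catechin | Oc1cc(O)c2c(c1)O[C@H](c1ccc(O)c(O)c1)[C@H](O)[C@H]2c1c(O)ccc2c1O[C@H](c1ccc(O)c(O)c1)[C@H](O)[C@H]2c1c(O)cc(O)c2c1O[C@H](c1ccc(O)c(O)c1)[C@@H](O)C2 | target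

Total step count: 24. Longest linear sequence: 18 steps (11 to 42, steps 7 to 24). The upper fragment takes steps 1 to 6 and joins at step 21.

Steps most likely to fail

1) Step 21.
- What may go wrong: capture of the short-lived alkenylketene by the crowded alkyne may be slower than ketene dimerization, light-induced E to Z isomerization of the enone, or photodegradation of the many aryl ethers.
- Fallback: ketene generation is separated from light and from the valuable alkyne. The fallback sets out from 34.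
- Irradiation of 34 in aqueous THF, where water traps the ketene at once, should give the β,γ-unsaturated acid F1.
- 1-Chloro-N,N,2-trimethylprop-1-en-1-amine in CH2Cl2 should turn F1 into the acid chloride F2 under neutral conditions.
- Slow addition of F2 to 10 and Et3N in toluene at 80 to 110 °C should form the same alkenylketene 35 by dehydrochlorination, in the dark and at low stationary concentration with the alkyne in excess.
- The thermal cascade through 36, 37 and 38 then comes back to the route at 39.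

2) Step 19.
- What may go wrong: the catalyst may not turn over at the internal alkene, whose allylic carbon bears the lower unit, or ruthenium hydride species may move the double bond into conjugation with the lower ring A, with loss of C4.
- Fallback: metathesis is replaced by cleavage and olefination. The fallback sets out from 30.
- Lemieux–Johnson cleavage (OsO4 cat., NaIO4, 2,6-lutidine, dioxane–H2O) should give the α-aryl aldehyde F3.
- F3 is used at once in a Horner–Wadsworth–Emmons reaction with diethyl (3-diazo-2-oxopropyl)phosphonate (LiCl, i-Pr2NEt, MeCN, 0 °C, Masamune–Roush conditions, chosen to limit epimerization at C4).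
- This gives the E-diazo enone directly and comes back to the route at 34, without 32 and 33.

3) Step 23.
- What may go wrong: the oxyphosphonium salt may ionize at the electron-rich benzylic C2, with loss of stereospecificity and drift toward the 2,3-trans ring, or the crowded phenol may not close.
- Fallback: O1 is bonded from the other side, at C8a, so that the C2–O bond is never broken. The fallback sets out from 39.
- Tf2O and pyridine should give the aryl triflate F4.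
- HF·pyridine buffered with pyridine should remove only the alkyl silyl ether and give the alcohol F5.
- Dess–Martin periodinane should give the ketone F6.
- LiBH(s-Bu)3 in THF at −78 °C (Felkin–Anh control, no chelation) should give the 1,2-syn (2R) alcohol F7.
- Palladium-catalysed intramolecular aryl ether formation (Pd(OAc)2, 2-(di-tert-butylphosphino)-1,1'-binaphthyl, Cs2CO3, toluene, 80 °C, Buchwald–Hartwig etherification, retention at C2) should close ring C to the 7-O-triisopropylsilyl trimer F8.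
- Bu4NF then comes back to the route at 41.

Further compounds
F1 | step 21 | (3E,5R,6R,7S)-6-benzyloxy-7-[3,4-bis(benzyloxy)phenyl]-7-(tert-butyldimethylsiloxy)-5-(Cat8)hept-3-enoic acid | CC(C)(C)[Si](C)(C)O[C@@H](c3ccc(OCc9ccccc9)c(OCc9ccccc9)c3)[C@H](OCc9ccccc9)[C@H](/C=C/CC(=O)O)c1c(OCc9ccccc9)cc(OCc9ccccc9)c2c1O[C@H](c3ccc(OCc9ccccc9)c(OCc9ccccc9)c3)[C@@H](OCc9ccccc9)C2
F2 | step 21 | acid chloride of F1 | CC(C)(C)[Si](C)(C)O[C@@H](c3ccc(OCc9ccccc9)c(OCc9ccccc9)c3)[C@H](OCc9ccccc9)[C@H](/C=C/CC(=O)Cl)c1c(OCc9ccccc9)cc(OCc9ccccc9)c2c1O[C@H](c3ccc(OCc9ccccc9)c(OCc9ccccc9)c3)[C@@H](OCc9ccccc9)C2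
F3 | step 19 | 3-benzyloxy-4-[3,4-bis(benzyloxy)phenyl]-4-(tert-butyldimethylsiloxy)-2-(Cat8)butanal (configuration as in 30) | CC(C)(C)[Si](C)(C)O[C@@H](c3ccc(OCc9ccccc9)c(OCc9ccccc9)c3)[C@H](OCc9ccccc9)[C@H](C=O)c1c(OCc9ccccc9)cc(OCc9ccccc9)c2c1O[C@H](c3ccc(OCc9ccccc9)c(OCc9ccccc9)c3)[C@@H](OCc9ccccc9)C2
F4 | step 23 | C8a-O-triflate of 39 | CC(C)(C)[Si](C)(C)O[C@@H](c3ccc(OCc9ccccc9)c(OCc9ccccc9)c3)[C@H](OCc9ccccc9)[C@H](c1ccc(O[Si](C(C)C)(C(C)C)C(C)C)c([C@@H]4[C@@H](OCc9ccccc9)[C@@H](c3ccc(OCc9ccccc9)c(OCc9ccccc9)c3)Oc5cc(OCc9ccccc9)cc(OCc9ccccc9)c45)c1OS(=O)(=O)C(F)(F)F)c1c(OCc9ccccc9)cc(OCc9ccccc9)c2c1O[C@H](c3ccc(OCc9ccccc9)c(OCc9ccccc9)c3)[C@@H](OCc9ccccc9)C2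
F5 | step 23 | (2S)-alcohol with C8a triflate and C7 silyl ether | O[C@@H](c3ccc(OCc9ccccc9)c(OCc9ccccc9)c3)[C@H](OCc9ccccc9)[C@H](c1ccc(O[Si](C(C)C)(C(C)C)C(C)C)c([C@@H]4[C@@H](OCc9ccccc9)[C@@H](c3ccc(OCc9ccccc9)c(OCc9ccccc9)c3)Oc5cc(OCc9ccccc9)cc(OCc9ccccc9)c45)c1OS(=O)(=O)C(F)(F)F)c1c(OCc9ccccc9)cc(OCc9ccccc9)c2c1O[C@H](c3ccc(OCc9ccccc9)c(OCc9ccccc9)c3)[C@@H](OCc9ccccc9)C2
F6 | step 23 | C2 ketone with C8a triflate and C7 silyl ether | O=C(c3ccc(OCc9ccccc9)c(OCc9ccccc9)c3)[C@H](OCc9ccccc9)[C@H](c1ccc(O[Si](C(C)C)(C(C)C)C(C)C)c([C@@H]4[C@@H](OCc9ccccc9)[C@@H](c3ccc(OCc9ccccc9)c(OCc9ccccc9)c3)Oc5cc(OCc9ccccc9)cc(OCc9ccccc9)c45)c1OS(=O)(=O)C(F)(F)F)c1c(OCc9ccccc9)cc(OCc9ccccc9)c2c1O[C@H](c3ccc(OCc9ccccc9)c(OCc9ccccc9)c3)[C@@H](OCc9ccccc9)C2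
F7 | step 23 | (2R)-alcohol (1,2-syn) with C8a triflate and C7 silyl ether | O[C@H](c3ccc(OCc9ccccc9)c(OCc9ccccc9)c3)[C@H](OCc9ccccc9)[C@H](c1ccc(O[Si](C(C)C)(C(C)C)C(C)C)c([C@@H]4[C@@H](OCc9ccccc9)[C@@H](c3ccc(OCc9ccccc9)c(OCc9ccccc9)c3)Oc5cc(OCc9ccccc9)cc(OCc9ccccc9)c45)c1OS(=O)(=O)C(F)(F)F)c1c(OCc9ccccc9)cc(OCc9ccccc9)c2c1O[C@H](c3ccc(OCc9ccccc9)c(OCc9ccccc9)c3)[C@@H](OCc9ccccc9)C2
F8 | step 23 | 7-O-triisopropylsilyl ether of 41 | c9ccccc9COc1cc(OCc9ccccc9)c2c(c1)O[C@H](c3ccc(OCc9ccccc9)c(OCc9ccccc9)c3)[C@H](OCc9ccccc9)[C@H]2c1c(O[Si](C(C)C)(C(C)C)C(C)C)ccc2c1O[C@H](c3ccc(OCc9ccccc9)c(OCc9ccccc9)c3)[C@H](OCc9ccccc9)[C@H]2c1c(OCc9ccccc9)cc(OCc9ccccc9)c2c1O[C@H](c3ccc(OCc9ccccc9)c(OCc9ccccc9)c3)[C@@H](OCc9ccccc9)C2
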